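| setting | maple | oak | flask |
|---|---|---|---|
| substrate | 0.050 M | 0.034 M | 0.050 M |
| enzyme | 0.075 mol% | 0.075 mol% | 0.075 mol% |
| remark | the very flask that is asked about, followed so far | run made earlier |  |

maple run (percent of the substrate charged)

| time / h | product / % | substrate / % |
|---|---|---|
| 2.00 | 36.2 | 64.1 |
| 4.00 | 53.5 | 48.4 |
| 6.00 | 60.9 | 39.0 |
| 12.0 | 74.2 | 27.4 |
| 25.0 | 82.9 | 18.6 |

oak run (percent of the substrate charged)

| time / d | product / % | substrate / % |
|---|---|---|
| 1.04 | 69.5 | 29.8 |
| 2.08 | 79.5 | 20.4 |
| 3.00 | 80.5 | 18.6 |
| 4.00 | 83.7 | 14.7 |
| 5.00 | 84.3 | 18.0 |

(scatter of a reading: 1 percentage point)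



- apparent order in enzyme when 50% of the substrate are converted (percent change of the rate of making product for one percent more enzyme charged)

**Charge ratio.** Maple and oak carry the same loading, so going from oak to maple multiplies enzyme and substrate together by 1.47, whose logarithm is 0.386.

**The stretch.** Compare the two clocks at equal fractions of the charge turned to product. Oak shows 69.5% after 1.04 d; on a straight line between its readings, maple gets there after 9.88 h. That gives 2.53: call it the stretch, oak's time over maple's time to one conversion. At 79.5%, oak's 2.08 d against maple's 19.9 h gives 2.51.

**Your estimate.** Enzyme lost on a clock of its own costs the slower flask more per conversion, and the stretch grows along the run. These two readings stay level, 2.53 against 2.51, so they show no such growth. As a working assumption, let the rate at a fixed conversion follow the enzyme charge, and you commit to an order of 1.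

**Weak link.** A scatter of 1 percentage point moves maple's second time by 1.49 h, which is 7.50% of it. That slip in the second stretch is wider than the gap between the two readings, so a slow growth can hide in them, and your order stays an assumption. Divided by 0.386, the slip puts about 0.195 on the power of the charge ratio that the stretch stands for.

**The result.** The forecast, against your 1, is 1.5, with the remark “The substrate and enzyme effects are confounded”. The flask gives 1.0. At 50% conversion, reached after 0.151 d, 73.9% of the catalyst is still enzyme.

    substrate + enzyme → product + enzyme, rate k1*[substrate]^2*[enzyme]/(1 + ([substrate]/Kh1)^2) (0.0880 M, k = 2.00 × 10⁵ M⁻² h⁻¹)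
    2 enzyme → spent catalyst (k = 1300 M⁻¹ h⁻¹)

After 0.500 d the flask holds 73.3% product. Multiplied by the stretch, that time puts the same conversion in oak at about 1.26 d.

All runs are simulated with constants of no real substance, noise included.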